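## Retrosynthetic overview
1. Endgame: 21 comes from aryl-drimene 16 by phenol dearomatisation to a quinone monoketal, face-selective Weitz–Scheffer epoxidation (C1′, C2′), anti-selective ketone reduction (C6′) and one acidic global deprotection. The quinol ring is bought as an arene.
2. C11–C1′ bond: hydroboration of the exocyclic diene 10 (sets C9), then B-alkyl Suzuki–Miyaura coupling with bromide 14.
3. Ring A: the enabling feature is C4, which carries a methyl group (C14) and, next to C3, an oxidised one-carbon branch (C13H2OH). A quaternary C–CHO array is the retron of an epoxide-to-aldehyde 1,2-shift, so C13 is put back into the ring between C3 and C4. Ring A is thus traced to the seven-membered ring C10–C1–C2–C3–C13–C4–C5 of the 4,13-epoxide 6.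
4. In that ring, C5–C4(CH3)=C13 is the isopropenyl group of (R)-carvone, closed by RCM onto a pentenyl chain. Carvone supplies ring B, C12, C13, C14 and the only purchased stereocentre C5, from which C10, C4 and C9 are relayed.
5. Ring order: B (carvone), then the seven-membered proto-A ring (RCM), then A (contraction), then the oxirane on the dearomatised arene ring.

Key step: step 5

Numbering: drimane numbering is used (ring A = C1–C5, C10; ring B = C5–C10; C11 on C9, C12 on C8, C13 = 4α branch, C14 = 4β methyl, C15 on C10). The quinol ring runs from C1′ (bears C11) to C6′ (carbinol).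

Assumption: either N-benzylcinchonidinium or N-benzylcinchoninium chloride directs the peroxide to the required face of dienone 18; the pseudoenantiomer that does so is chosen by trial.

## Route

Step 1
Reactants: 1 (R)-(−)-carvone
Product: 2 (5R)-6-methylcarvone (both C6 epimers, used together)
Conditions: LDA, THF, −78 °C; MeI, −78 → 0 °C
Reagents that add atoms: iodomethane, CI
Why: Kinetic α′-deprotonation gives the cross-conjugated lithium dienolate and enolate alkylation installs the future C15 methyl group; the new centre (future C10) is planarised again in step 2, so its configuration does not matter.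

Step 2
Reactants: 2 (5R)-6-methylcarvone; 3 5-iodopent-1-ene
Product: 4 (5S,6S)-2,6-dimethyl-6-(pent-4-en-1-yl)-5-(prop-1-en-2-yl)cyclohex-2-en-1-one
Conditions: LDA, THF, −78 °C; DMPU, 3, −78 °C → rt
Reagents that add atoms: none
Why: In this second enolate alkylation (DMPU raises the reactivity of the tetrasubstituted dienolate towards the unactivated iodide) the electrophile enters anti to the neighbouring C5 isopropenyl group, so quaternary C10 is set by substrate control with the chain trans and the methyl cis to isopropenyl, as the trans ring fusion requires.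

Step 3
Reactants: 4 dialkylated carvone
Product: 5 (4aS,9aS)-2,5,9a-trimethyl-4,4a,7,8,9,9a-hexahydro-1H-benzo[7]annulen-1-one (trans-fused, C4=C13 olefin)
Conditions: (H2IMes)(PCy3)Cl2Ru=CHPh (5 mol %), CH2Cl2 (high dilution), 40 °C
Reagents that add atoms: none
Why: Ring-closing metathesis of the monosubstituted with the 1,1-disubstituted olefin closes the seven-membered ring C10–C1–C2–C3–C13–C4–C5 as its trisubstituted olefin, the two chains being gauche (diequatorial) and the electron-poor enone olefin inert; no stereocentre is formed.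

Step 4
Reactants: 5 bicyclic dienone
Product: 6 4α,13α-epoxide of 5
Conditions: mCPBA, CH2Cl2, 0 °C
Reagents that add atoms: meta-chloroperbenzoic acid, O=C(OO)c1cccc(Cl)c1
Why: Prilezhaev epoxidation picks the electron-rich C4=C13 olefin over the enone and attacks the α-face, anti to the axial 10β-methyl group that overhangs C4, which sets C4 and C13 (oxygen α).

Step 5
Reactants: 6 4α,13α-epoxide
Product: 7 9-oxo-11-nordrim-7-en-13-al (4β-CH3 axial, 4α-CHO equatorial, 5α-H, 10β-CH3)
Conditions: MABR (2.2 equiv, from Me3Al and 4-bromo-2,6-di-tert-butylphenol), CH2Cl2, −78 → −40 °C; 1 M HCl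
Reagents that add atoms: none
Why: MABR binds the oxirane oxygen, the tertiary C4–O bond ionises, and the C3–C13 σ-bond migrates from C13 to C4 on the side opposite the departing oxygen while C13 becomes the aldehyde carbon, so C13 is extruded from the seven-membered ring and ring A (C1–C2–C3–C4–C5–C10) appears in its final size in a pure isomerisation. The closest known reaction type is the Lewis-acid Meinwald (semipinacol-type) rearrangement of trisubstituted epoxides to α-quaternary aldehydes, including the contraction of 1-methylcycloalkene oxides to 1-methylcycloalkanecarbaldehydes. Ring A is closed by a suprafacial 1,2-alkyl shift through a three-centre C3/C13/C4 transition state and not by a cyclisation, and no other ring is formed. The only new stereocentre, quaternary C4, is controlled by inversion at C4, so the α-oxirane (itself relayed from the 10β-methyl group) should deliver the 4β-axial CH3 and the 4α-equatorial CHO and thereby tell the two one-carbon branches at C4 apart at the right oxidation level. The step needs C4–O over C13–O cleavage, which the tertiary versus secondary cation secures, and C3 shift over the C13–H hydride shift, which is favoured by the very bulky, non-nucleophilic aluminium aryloxide (the Lewis acid of choice for aldehyde rather than ketone formation from trisubstituted epoxides), by the low temperature and by the release of cycloheptane strain. The hindered enone only ties up a second equivalent of Lewis acid, and the product has no α-hydrogen, so C4 cannot epimerise.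

Step 6
Reactants: 7 keto aldehyde
Product: 8 13-hydroxy-11-nordrim-7-en-9-one
Conditions: NaBH4, CH2Cl2/MeOH, −78 °C
Reagents that add atoms: none
Why: In this chemoselective borohydride reduction the aldehyde reacts at −78 °C far faster than the conjugated C9 ketone flanked by quaternary C10 and the C8 methyl group; no stereocentre is formed.

Step 7
Reactants: 8 hydroxy enone
Product: 9 13-(tert-butyldimethylsilyloxy)-11-nordrim-7-en-9-one
Conditions: TBSCl, imidazole, DMF, rt
Reagents that add atoms: tert-butyldimethylsilyl chloride, CC(C)(C)[Si](C)(C)Cl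
Why: Standard silylation of the primary neopentyl alcohol masks it for the ylide, borane, oxidant and hydride to come; no stereocentre is touched.

Step 8
Reactants: 9 silyloxy enone
Product: 10 13-(tert-butyldimethylsilyloxy)drima-7,9(11)-diene
Conditions: Ph3PCH3Br, KOtBu, toluene, 90 °C
Reagents that add atoms: methyltriphenylphosphonium bromide, C[P+](c1ccccc1)(c1ccccc1)c1ccccc1.[Br-]
Why: Wittig methylenation with excess ylide at elevated temperature is the standard answer to a hindered ketone that has no α-hydrogen to lose, and it adds C11; no stereocentre is formed.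

Step 9
Reactants: 11 4-bromo-2,5-dimethoxybenzaldehyde
Product: 12 4-bromo-5-hydroxy-2-methoxybenzaldehyde
Conditions: DL-methionine, conc. H2SO4, rt → 50 °C
Reagents that add atoms: none
Why: In this regioselective acid-mediated O-demethylation the 2-methoxy group is tied up in conjugation with the protonated formyl group, so only the 5-methoxy group (meta to CHO) is protonated on oxygen and hands its methyl group to the thioether by SN2.

Step 10
Reactants: 12 bromo hydroxy aldehyde
Product: 13 2-bromo-5-(hydroxymethyl)-4-methoxyphenol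
Conditions: NaBH4, THF/MeOH, 0 °C
Reagents that add atoms: none
Why: Borohydride reduction of the aryl aldehyde leaves bromide and phenol untouched; no stereocentre is formed.

Step 11
Reactants: 13 bromo diol
Product: 14 1-bromo-5-methoxy-2-(triisopropylsilyloxy)-4-[(triisopropylsilyloxy)methyl]benzene
Conditions: TIPSCl (2.4 equiv), imidazole, DMF, rt → 40 °C
Reagents that add atoms: triisopropylsilyl chloride, CC(C)[Si](Cl)(C(C)C)C(C)C
Why: Double silylation protects phenol and benzylic alcohol in one operation with a group that withstands the basic coupling, while the aryl silyl ether remains by far the more fluoride-labile of the two.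

Step 12
Reactants: 10 diene; 14 aryl bromide
Product: 16 13-(tert-butyldimethylsilyloxy)-11-[5-methoxy-2-(triisopropylsilyloxy)-4-(triisopropylsilyloxymethyl)phenyl]drim-7-ene (9α-H), via B-[13-(tert-butyldimethylsilyloxy)drim-7-en-11-yl]-9-BBN 15 (not isolated)
Conditions: 9-BBN-H, THF, 60 °C; then 14, Pd(OAc)2 (5 mol %), SPhos (10 mol %), aq. K3PO4, THF/DMF, 60 °C
Reagents that add atoms: 9-borabicyclo[3.3.1]nonane, B1C2CCCC1CCC2 (its boryl group stays only in 15; 16 keeps its hydrogen at C9)
Why: In this hydroboration/B-alkyl Suzuki–Miyaura sequence 9-BBN adds to the less hindered 1,1-disubstituted C9=C11 bond of the diene with boron on C11 and delivers hydrogen to C9 from the α-face, anti to the 10β-methyl group, which sets C9 (9α-H, C11 equatorial), and the primary alkylborane is then coupled by an electron-rich biarylphosphine palladium catalyst.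

Step 13
Reactants: 16 aryl-drimene
Product: 17 2-[13-(tert-butyldimethylsilyloxy)drim-7-en-11-yl]-4-methoxy-5-[(triisopropylsilyloxy)methyl]phenol
Conditions: TBAF/AcOH (1:1, 1.1 equiv), THF, 0 °C
Reagents that add atoms: none
Why: In this chemoselective desilylation buffered fluoride cleaves the aryl silyl ether, whose phenoxide is much the better leaving group, well before the primary alkyl TIPS and neopentyl TBS ethers; no stereocentre is touched.

Step 14
Reactants: 17 phenol
Product: 18 2-[13-(tert-butyldimethylsilyloxy)drim-7-en-11-yl]-4,4-dimethoxy-5-[(triisopropylsilyloxy)methyl]cyclohexa-2,5-dien-1-one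
Conditions: PhI(OAc)2, MeOH, 0 °C
Reagents that add atoms: methanol, CO
Why: In this hypervalent-iodine oxidative dearomatisation of a 4-methoxyphenol the phenol carbon C6′ becomes the ketone and C3′ takes up methanol to give the dimethyl ketal, so the regiochemistry of the monoketal is fixed by the oxygen that step 13 set free.

Step 15
Reactants: 18 quinone monoketal
Product: 19 C1′,C2′-epoxide of 18 (configuration as in the target)
Conditions: t-BuOOH, N-benzylcinchonidinium or N-benzylcinchoninium chloride (15 mol %, the pseudoenantiomer found to give 19), aq. NaOH (cat.), toluene, 0 °C → rt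
Reagents that add atoms: tert-butyl hydroperoxide, CC(C)(C)OO
Why: In this Weitz–Scheffer epoxidation under chiral phase-transfer catalysis the peroxide adds to the only unsubstituted β-carbon (C2′), the other one (C4′) being blocked by its CH2OTIPS group, and the ion-paired cinchona ammonium cation selects the face of the flat dienone, which sets C1′ and C2′ by reagent control because the drimane stereocentres are too remote.

Step 16
Reactants: 19 epoxy dienone ketal
Product: 20 C6′ alcohol of 19 (OH anti to the oxirane oxygen, cis to C11)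
Conditions: DIBAL-H, THF, −78 °C; Rochelle salt
Reagents that add atoms: none
Why: In this 1,2-reduction of the epoxy enone the aluminium can coordinate to the oxirane oxygen and the opposite face is covered by the drimanylmethyl group on the adjacent quaternary C1′, so hydride should enter syn to the oxirane and set C6′ with its hydroxyl anti to it.

Step 17
Reactants: 20 epoxy alcohol ketal
Product: 21 epoxypholamin A
Conditions: 48 % aq. HF, MeCN, 0 °C → rt
Reagents that add atoms: water, O
Why: In this acidic global deprotection HF cleaves both silyl ethers and the aqueous acid hydrolyses the dimethyl ketal to the C3′ enone, conditions that epoxyquinols and the trisubstituted C7=C8 olefin tolerate; no stereocentre is touched.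

## Compound list
1 | (R)-(−)-carvone | CC1=CC[C@H](CC1=O)C(C)=C | starting material
2 | (5R)-6-methylcarvone, C6 epimers | CC1=CC[C@H](C(C)C1=O)C(C)=C | intermediate
3 | 5-iodopent-1-ene | C=CCCCI | starting material
4 | (5S,6S)-2,6-dimethyl-6-(pent-4-en-1-yl)-5-(prop-1-en-2-yl)cyclohex-2-en-1-one | CC1=CC[C@@H](C(C)=C)[C@](C)(CCCC=C)C1=O | intermediate
5 | (4aS,9aS)-2,5,9a-trimethyl-4,4a,7,8,9,9a-hexahydro-1H-benzo[7]annulen-1-one | CC1=CC[C@H]2C(C)=CCCC[C@]2(C)C1=O | intermediate
6 | 4α,13α-epoxide of 5 | CC1=CC[C@H]2[C@]3(C)O[C@@H]3CCC[C@]2(C)C1=O | intermediate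
7 | 9-oxo-11-nordrim-7-en-13-al | CC1=CC[C@H]2[C@](C)(C=O)CCC[C@]2(C)C1=O | intermediate
8 | 13-hydroxy-11-nordrim-7-en-9-one | CC1=CC[C@H]2[C@](C)(CO)CCC[C@]2(C)C1=O | intermediate
9 | 13-(tert-butyldimethylsilyloxy)-11-nordrim-7-en-9-one | CC1=CC[C@H]2[C@](C)(CO[Si](C)(C)C(C)(C)C)CCC[C@]2(C)C1=O | intermediate
10 | 13-(tert-butyldimethylsilyloxy)drima-7,9(11)-diene | CC1=CC[C@H]2[C@](C)(CO[Si](C)(C)C(C)(C)C)CCC[C@]2(C)C1=C | intermediate
11 | 4-bromo-2,5-dimethoxybenzaldehyde | COc1cc(C=O)c(OC)cc1Br | starting material
12 | 4-bromo-5-hydroxy-2-methoxybenzaldehyde | Oc1cc(C=O)c(OC)cc1Br | intermediate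
13 | 2-bromo-5-(hydroxymethyl)-4-methoxyphenol | Oc1cc(CO)c(OC)cc1Br | intermediate
14 | 1-bromo-5-methoxy-2-(triisopropylsilyloxy)-4-[(triisopropylsilyloxy)methyl]benzene | COc1cc(Br)c(O[Si](C(C)C)(C(C)C)C(C)C)cc1CO[Si](C(C)C)(C(C)C)C(C)C | intermediate
15 | B-[13-(tert-butyldimethylsilyloxy)drim-7-en-11-yl]-9-BBN (not isolated) | CC1=CC[C@H]2[C@](C)(CO[Si](C)(C)C(C)(C)C)CCC[C@]2(C)[C@H]1CB1C2CCCC1CCC2 | intermediate
16 | 13-(TBSO)-11-[5-methoxy-2-(TIPSO)-4-(TIPSOCH2)phenyl]drim-7-ene | CC1=CC[C@H]2[C@](C)(CO[Si](C)(C)C(C)(C)C)CCC[C@]2(C)[C@H]1Cc1cc(OC)c(CO[Si](C(C)C)(C(C)C)C(C)C)cc1O[Si](C(C)C)(C(C)C)C(C)C | intermediate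
17 | 2-[13-(TBSO)drim-7-en-11-yl]-4-methoxy-5-(TIPSOCH2)phenol | CC1=CC[C@H]2[C@](C)(CO[Si](C)(C)C(C)(C)C)CCC[C@]2(C)[C@H]1Cc1cc(OC)c(CO[Si](C(C)C)(C(C)C)C(C)C)cc1O | intermediate
18 | 2-[13-(TBSO)drim-7-en-11-yl]-4,4-dimethoxy-5-(TIPSOCH2)cyclohexa-2,5-dien-1-one | CC1=CC[C@H]2[C@](C)(CO[Si](C)(C)C(C)(C)C)CCC[C@]2(C)[C@H]1CC1=CC(OC)(OC)C(CO[Si](C(C)C)(C(C)C)C(C)C)=CC1=O | intermediate
19 | C1′,C2′-epoxide of 18 | CC1=CC[C@H]2[C@](C)(CO[Si](C)(C)C(C)(C)C)CCC[C@]2(C)[C@H]1C[C@@]12O[C@@H]1C(OC)(OC)C(CO[Si](C(C)C)(C(C)C)C(C)C)=CC2=O | intermediate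
20 | C6′ alcohol of 19, OH anti to the oxirane | CC1=CC[C@H]2[C@](C)(CO[Si](C)(C)C(C)(C)C)CCC[C@]2(C)[C@H]1C[C@@]12O[C@@H]1C(OC)(OC)C(CO[Si](C(C)C)(C(C)C)C(C)C)=C[C@H]2O | intermediate
21 | epoxypholamin A | CC1=CC[C@H]2[C@](C)(CO)CCC[C@]2(C)[C@H]1C[C@@]12O[C@@H]1C(=O)C(CO)=C[C@H]2O | target

## Step count and risks
Total step count: 17. Longest linear sequence: 14 (steps 1–8 and 12–17, from carvone).

**Steps most likely to fail**

1. **Step 5.** The 1,2-hydride shift from C13 to C4, or proton loss from the incipient C4 cation, may outrun the C3 shift. The fallback sets out from 6 and returns at 8, and it makes the hydride shift the intended reaction.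
   - Epoxide 6 is isomerised (LiClO4, toluene, reflux) to the seven-membered 9,13-dione F1.
   - SO2Cl2 chlorinates the more substituted α-carbon C4 from the open α-face to give the 4α-chloro ketone F2.
   - A Favorskii rearrangement under heterogeneous conditions (NaOMe, DME) follows. The C3 enolate displaces chloride with inversion, and the cyclopropanone opens towards the less substituted C3 carbanion. This again contracts the seven-membered ring to ring A and gives methyl 9-oxo-11-nordrim-7-en-13-oate F3.
   - LiAlH4 gives 11-nordrim-7-ene-9,13-diol F4, and MnO2 reoxidises only the allylic C9 alcohol to 8.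

2. **Step 15.** Facial selectivity may be poor: the ion-paired catalyst may not distinguish the two faces of an α-alkylated dienone, and the drimane unit is too remote to help. The fallback sets out from 18 and returns at 21, replacing reagent control by an auxiliary in the ketal.
   - Transketalisation of 18 with (2R,4R)-pentane-2,4-diol (BF3·OEt2, DME) gives the C2-symmetric spiro-dioxane dienone F5, whose axial methyl group shields one ring face.
   - Plain Weitz–Scheffer epoxidation (H2O2, K2CO3, aq. THF) gives the spiro-dioxane epoxide F6.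
   - DIBAL-H gives the spiro-dioxane epoxy alcohol F7, and aq. HF/MeCN releases 21.

3. **Step 12.** Transmetalation of the β-branched alkylborane to an ortho-silyloxy arylpalladium species may be slow, with protodeboronation and hydrodebromination taking over. The fallback sets out from 15 and 14 and returns at 16, forming the C11–aryl bond by carbonyl addition.
   - Borane 15 is oxidised (NaOH, H2O2) to 13-(TBSO)drim-7-en-11-ol F8.
   - Dess–Martin oxidation gives 13-(TBSO)drim-7-en-11-al F9.
   - The aryllithium F10 (from 14, n-BuLi, THF, −78 °C) adds to F9 to give the C11 carbinols F11.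
   - Barton–McCombie deoxygenation through the S-methyl xanthates F12 (NaH, CS2, MeI; then Bu3SnH, AIBN, toluene, 80 °C) gives 16.

## Further compounds
F1 | step 5 | seven-membered 9,13-dione (C4–H, epimers) | CC1=CC[C@H]2C(C)C(=O)CCC[C@]2(C)C1=O
F2 | step 5 | 4α-chloro ketone | CC1=CC[C@H]2[C@](C)(Cl)C(=O)CCC[C@]2(C)C1=O
F3 | step 5 | methyl 9-oxo-11-nordrim-7-en-13-oate | CC1=CC[C@H]2[C@](C)(C(=O)OC)CCC[C@]2(C)C1=O
F4 | step 5 | 11-nordrim-7-ene-9,13-diol (C9 epimers) | CC1=CC[C@H]2[C@](C)(CO)CCC[C@]2(C)C1O
F5 | step 15 | spiro-dioxane dienone | CC1=CC[C@H]2[C@](C)(CO[Si](C)(C)C(C)(C)C)CCC[C@]2(C)[C@H]1CC1=CC2(O[C@H](C)C[C@@H](C)O2)C(CO[Si](C(C)C)(C(C)C)C(C)C)=CC1=O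
F6 | step 15 | spiro-dioxane epoxide | CC1=CC[C@H]2[C@](C)(CO[Si](C)(C)C(C)(C)C)CCC[C@]2(C)[C@H]1C[C@@]12O[C@@H]1C1(O[C@H](C)C[C@@H](C)O1)C(CO[Si](C(C)C)(C(C)C)C(C)C)=CC2=O
F7 | step 15 | spiro-dioxane epoxy alcohol | CC1=CC[C@H]2[C@](C)(CO[Si](C)(C)C(C)(C)C)CCC[C@]2(C)[C@H]1C[C@@]12O[C@@H]1C1(O[C@H](C)C[C@@H](C)O1)C(CO[Si](C(C)C)(C(C)C)C(C)C)=C[C@H]2O
F8 | step 12 | 13-(TBSO)drim-7-en-11-ol | CC1=CC[C@H]2[C@](C)(CO[Si](C)(C)C(C)(C)C)CCC[C@]2(C)[C@H]1CO
F9 | step 12 | 13-(TBSO)drim-7-en-11-al | CC1=CC[C@H]2[C@](C)(CO[Si](C)(C)C(C)(C)C)CCC[C@]2(C)[C@H]1C=O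
F10 | step 12 | aryllithium | [Li]c1cc(OC)c(CO[Si](C(C)C)(C(C)C)C(C)C)cc1O[Si](C(C)C)(C(C)C)C(C)C
F11 | step 12 | C11 carbinols (C11 epimers) | CC1=CC[C@H]2[C@](C)(CO[Si](C)(C)C(C)(C)C)CCC[C@]2(C)[C@H]1C(O)c1cc(OC)c(CO[Si](C(C)C)(C(C)C)C(C)C)cc1O[Si](C(C)C)(C(C)C)C(C)C
F12 | step 12 | S-methyl xanthates (C11 epimers) | CC1=CC[C@H]2[C@](C)(CO[Si](C)(C)C(C)(C)C)CCC[C@]2(C)[C@H]1C(OC(=S)SC)c1cc(OC)c(CO[Si](C(C)C)(C(C)C)C(C)C)cc1O[Si](C(C)C)(C(C)C)C(C)C
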